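All runs were computed for an exercise; scatter was added.

The constants of these steps are hidden, so two of us argue from the readings. One of us made the forecast; I hold the other view.

| flask | substrate | partner | free catalyst | remark |
|---|---|---|---|---|
| teal | 0.10 M | 0.15 M | 2 mM | the very flask that is asked about, followed so far |
| green | 0.10 M | 0.15 M | 4 mM | run made earlier |
| flask | 0.10 M | 0.150 M | 2.0 mM |  |
teal run (percent of the substrate charged)

| time / s | product / % | substrate / % |
|---|---|---|
| 30.0 | 24 | 73 |
| 60.0 | 47 | 49 |
| 90.0 | 59 | 35 |
| 120 | 73 | 26 |

green run (percent of the substrate charged)

| time / min | product / % | substrate / % |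
|---|---|---|
| 1.00 | 65 | 33 |
| 2.00 | 92 | 7 |
| 3.00 | 99 | 1 |
| 4.00 | 98 | 4 |

(readings scatter by 2 percentage points)
1. apparent order in partner when 30% of the substrate are converted (percent change of the rate of making product for one percent more partner charged)
2. apparent order in free catalyst when 30% of the substrate are converted (percent change of the rate of making product for one percent more free catalyst charged)
- a species is counted by the substrate in it: one resting dimer counts as two
- the analysis behind the earlier runs scatters by 2 percentage points, standard deviation
- candidate steps: partner + catalyst intermediate A -> catalyst intermediate B; substrate + free catalyst <-> catalyst intermediate A; catalyst intermediate B <-> free catalyst + product; 2 catalyst intermediate A <-> resting dimer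
- no earlier run changes the charge of partner; that part of a forecast is a guess

The forecast treats the teal substrate as a first-order decay. On teal its constant holds: 0.0119 s⁻¹ at 60.0 s and 0.0112 s⁻¹ at 120 s. It concludes “Substrate binding is mostly limiting, with partner capture fast”, and it gives 0.25 for partner and 0.85 for free catalyst, calling the partner value a guess.

My view is that the catalyst sits loaded with substrate, so the rate follows partner. Each product uses one partner, so I take partner left as close to its charge minus the product formed. I carry one quantity: the logarithm of partner charged over partner left, divided by time. This is the inverse of a time constant, a pseudo-first-order constant. On teal it reads 0.376 min⁻¹ at 60.0 s, the partner constant. At 120 s it reads 0.333 min⁻¹. So teal fits both views.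

Green separates the two ends. Its substrate constant rises from 0.0185 s⁻¹ at 1.00 min to 0.0222 s⁻¹ at 2.00 min. I take that reading, with its scatter of 2 percentage points, as a sign that at high substrate the rate does not follow substrate. Its partner constant falls from 0.568 min⁻¹ to 0.475 min⁻¹, with substrate down to 7%. I join the ends: the rate follows partner at high substrate and substrate at low substrate. At 30% conversion the flask is at the high end, so I commit to order one in partner. Green over teal at 1.00 min gives me 0.595 in free catalyst, lower than the forecast's value.

The simulation gives 1.1 in partner and 0.74 in free catalyst.

    partner + catalyst intermediate A → catalyst intermediate B (k = 7.00 L mol⁻¹ s⁻¹)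
    substrate + free catalyst ⇌ catalyst intermediate A (K = 140 L mol⁻¹, k = 49.0 L mol⁻¹ s⁻¹)
    catalyst intermediate B ⇌ free catalyst + product (K = 0.140 M, k = 23.0 s⁻¹)
    2 catalyst intermediate A ⇌ resting dimer, settled at all times (K = 510 L mol⁻¹)

The forecast's view has its region at the late end: at 4.00 min the flask holds substrate 2.03%, and free catalyst is 53.7% of the catalyst charged, against 14.3% at 0.400 min. The partner constant from teal gives 0.0451 M min⁻¹ at 30% conversion, and the flask's rate at that conversion, reached at 0.573 min, is 0.0437 M min⁻¹. For a flask with twice the partner, the same constant gives 0.280 min to that conversion, and that flask took 0.304 min.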